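- Over the minutes around mid-conversion the earlier runs looked pseudo-first-order in starting material, so I read a constant per amount of catalyst, kc, from the fall of c(starting material) in each run.

in all of them: gas 16 mM (held)
- midnight: starting material 0.19 M; free catalyst 0.85 mM; run made earlier
- winter: starting material 0.19 M; free catalyst 1.3 mM; run made earlier
- summer: starting material 0.29 M; free catalyst 0.61 mM; run made earlier
- flask: starting material 0.19 M; free catalyst 0.61 mM

- midnight (time / min: product / %, starting material / %): 2.00: 30, 73; 6.00: 68, 36; 10.0: 87, 14; 15.0: 96, 5; 20.0: 98, 4; 30.0: 97, 0; 40.0: 102, 0
- winter (time / min: product / %, starting material / %): 2.00: 38, 61; 6.00: 79, 18; 10.0: 95, 7; 15.0: 96, 2; 20.0: 100, 0; 30.0: 100, 1; 40.0: 99, 1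
- summer (time / min: product / %, starting material / %): 3.00: 28, 74; 5.00: 43, 56; 10.0: 67, 32; 20.0: 93, 8; 40.0: 101, 2

(readings scatter by 1.5 percentage points)

- at the start none of the gas is in solution

* factor on the rate of making product when 50% of the starting material are converted if free catalyst is charged twice over
* factor on the rate when 50% of the starting material are converted if free catalyst is charged at 3.0 mM instead

- Between 2.00 min and 6.00 min the midnight run gave kc = 0.208 /mM/min, and I doubted it at once: if a higher charge starved the catalyst of gas, kc should fall as c(free catalyst) rises.
- Winter, at the same c(starting material) as midnight but with 1.3 mM, read 0.235 /mM/min over the same minutes, not lower than the midnight reading, so these two runs did not show that fall; summer, with 0.61 mM and a higher c(starting material), read 0.183 /mM/min over later minutes, and since two settings differ there I drew nothing about the catalyst from it and kept the midnight value, which lies between the other two readings.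
- At 50% conversion in the flask, kc·c(free catalyst)·c(starting material) comes to 12.0 mM/min, and this rate that the catalyst asks for at its charge, the demand, is what I carried on.
- At 1.22 mM the demand is 24.1 mM/min, less than the 37.0 mM/min read as the average fall of starting material over the first 2.00 min of winter, so I committed to a factor of about 2.01.
- At 3.0 mM the demand is 59.3 mM/min, more than that winter reading, so I distrusted the proportional 4.92 and expected less, without being able to say how much less.
- The forecast gave 2 and 4.8, adding: “Gas supply could start limiting there, so my range extends lower.”
- The flask gave 1.93 and 3.75, and the forecast's second figure was 1.28 times the latter.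

    catalyst intermediate C → free catalyst + product (k = 92.0 /s)
    catalyst intermediate B → catalyst intermediate C (k = 49.0 /s)
    starting material + free catalyst → catalyst intermediate A (k = 4.20 /M/s)
    gas ⇌ partner, rate k4*(csat - [partner]) (kL = 0.0640 /s)
    partner + catalyst intermediate A → catalyst intermediate B (k = 310 /M/s)

- The gas step passes at most 61.4 mM/min, its rate at zero c(partner), which is the mass-transfer ceiling; the demand I had reckoned for the flask comes to 0.195 of this, and at 0.100 h, with 46.1% starting material left in the flask, partner stood at 0.0127 M.
- The demand I had reckoned at 3.0 mM comes to 0.966 of the ceiling, and the factor for that charge came out at 0.763 of the proportional one.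

(The data are calculated with constants of no real substance, noise included.)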